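**Retrosynthetic overview**

1. Numbering: C1=C2 (Z), C3=C4(C15H2OAc), C5H2, C6 (O-acyl), C7, C8 (lactone O), C9H2, C10 (CH3), C11(=C13H2), C12 (C=O). Late stage: silyl ethers off, C15–OAc by 1,3-transposition of a ring C3 bis-allylic alcohol, ten-membered ring by ring-closing metathesis at C1=C2 after a Nozaki–Hiyama–Kishi addition of a C4 alkenyl bromide to acrolein, C6 ester by Yamaguchi coupling.
2. The α-methylene lactone and the free C6–OH are released together by E1cB opening (retro-oxa-Michael) of a cis-fused 3,7-dioxabicyclo[3.3.0]octan-2-one in which C13 is still an ether carbon bound to O6.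
3. Key disconnection: that bicycle is made in one operation from an acyclic (E)-allylic alcohol whose O6 carries a CH2–CH(CO2tBu)2 group, by iodocarbocyclisation–lactonisation, which forms C11–C7 and O–C8.
4. Enabling feature: the oxygen on ring carbon C6 and the exocyclic methylene carbon C13 are 1,4-related through C7–C11 (O6–C6–C7–C11–C13), so C13 can serve as a one-carbon tether that delivers C11 to C7 through a five-membered ether ring (ring A) and the carboxyl oxygen to C8 (lactone ring B); the all-syn C6/C7/C8 triad with trans lactone fusion corresponds to syn addition across an E C7=C8 alkene.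
5. Ring order: ring A (temporary) and lactone ring B together (step 7), ring A opened (step 9), ten-membered carbocycle last (step 14). C10 comes from a Claisen chirality transfer, C6 from reagent-controlled allylation, and the side-chain acid from (R)-3-bromo-2-hydroxy-2-methylpropanoic acid.

Key step: step 7

Remark (assumption): the (4R,5R)-diazaborolidine controller in step 4 is taken to deliver the 2-bromoallyl group to the aldehyde face that gives the 4R alcohol, by analogy with the parent allyl reagent; its enantiomer is used if the sense is the reverse.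

**Route**

Step 1
Reactants: 1 rac-(E)-pent-3-en-2-ol
Product: 2 (S,E)-pent-3-en-2-ol (recovered unreacted enantiomer)
Conditions: immobilised Candida antarctica lipase B, vinyl acetate (0.55 equiv), pentane, 23 °C, stopped just past half conversion; distillation from the (R)-acetate
Reagents that add atoms: none
Why: Lipase (serine hydrolase) kinetic resolution by transesterification, in which the (R)-alcohol should be acylated much faster (empirical size rule for secondary alcohols, methyl against propenyl), so (S)-2 should remain enantioenriched; no stereocenter is made.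

Step 2
Reactants: 2 (S,E)-pent-3-en-2-ol
Product: 4 (S,E)-3-methylhex-4-enal, via allyl vinyl ether 3 (not isolated)
Conditions: ethyl vinyl ether (excess), Hg(OAc)2 (cat.), reflux; evaporate; PhMe, 150 °C, sealed tube
Reagents that add atoms: ethyl vinyl ether, C=COCC
Why: Transvinylation then Claisen [3,3] rearrangement through a chair with the carbinol methyl equatorial should transfer the carbinol chirality to the new methyl-bearing center (future C10, S) and give the E-propenyl group.

Step 3
Reactants: 4 (S,E)-3-methylhex-4-enal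
Product: 5 (2E,5S,6E)-5-methylocta-2,6-dienal
Conditions: Ph3P=CHCHO (1.1 equiv), PhMe, 80 °C
Reagents that add atoms: (triphenylphosphoranylidene)acetaldehyde, O=CC=P(c1ccccc1)(c1ccccc1)c1ccccc1
Why: Wittig two-carbon homologation with the stabilised formyl ylide should be E-selective and leaves the β-stereocenter untouched.

Step 4
Reactants: 5 (2E,5S,6E)-5-methylocta-2,6-dienal
Product: 6 (4R,5E,8S,9E)-2-bromo-8-methylundeca-1,5,9-trien-4-ol
Conditions: (4R,5R)-2-bromo-4,5-diphenyl-1,3-bis(p-tolylsulfonyl)-1,3,2-diazaborolidine (1.1 equiv), tributyl(2-bromoallyl)stannane (1.1 equiv), CH2Cl2, 0 → 23 °C; then 5, −78 °C; aqueous work-up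
Reagents that add atoms: tributyl(2-bromoallyl)stannane, C=C(Br)C[Sn](CCCC)(CCCC)CCCC
Why: Enantioselective 2-bromoallylation of the aldehyde (1,2-addition of a chiral allylborane through a chair-like six-membered transition state) should set the C6 carbinol (4R) under reagent control, the remote C10 center having no influence.

Step 5
Reactants: 7 di-tert-butyl malonate
Product: 8 di-tert-butyl 2-methylenemalonate
Conditions: (CH2O)n, KOAc, Cu(OAc)2 (cat.), AcOH, 95 °C; distillation
Reagents that add atoms: formaldehyde (as paraformaldehyde), C=O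
Why: Knoevenagel-type condensation with formaldehyde and dehydration, the bulky tert-butyl esters keeping the methylenemalonate monomeric.

Step 6
Reactants: 6 (4R,5E,8S,9E)-2-bromo-8-methylundeca-1,5,9-trien-4-ol; 8 di-tert-butyl 2-methylenemalonate
Product: 9 di-tert-butyl 2-({[(4R,5E,8S,9E)-2-bromo-8-methylundeca-1,5,9-trien-4-yl]oxy}methyl)malonate
Conditions: KOtBu (5 mol %), THF, 0 °C; then AcOH
Reagents that add atoms: none
Why: Base-catalysed oxa-Michael addition of the secondary alkoxide to the doubly activated alkene should place C13 on O6 as a one-carbon tether carrying the future C11/C12 malonate, without touching a stereocenter.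

Step 7
Reactants: 9 di-tert-butyl 2-({[(4R,5E,8S,9E)-2-bromo-8-methylundeca-1,5,9-trien-4-yl]oxy}methyl)malonate
Product: 11 tert-butyl 6-(2-bromoallyl)-4-[(2S,3E)-2-methylpent-3-en-1-yl]-2-oxo-3,7-dioxabicyclo[3.3.0]octane-1-carboxylate (cis-fused; both side chains exo; C6/C7/C8 as in the target), via iodide 10 (not isolated)
Conditions: I2 (3 equiv), Ti(OtBu)4 (1.5 equiv), CH2Cl2, 23 °C, dark; then 40 °C; aq. Na2S2O3
Reagents that add atoms: none
Why: I2 activates the only alkene that lies five atoms from the malonate carbon (C7=C8), and the Ti(OtBu)4-activated malonate carbon C11 attacks C7 anti to iodine (5-exo-trig closure of tetrahydrofuran ring A through O6 and C13) to give iodide 10, after which the tert-butyl ester cis to the iodoalkyl arm displaces iodide at C8 with inversion (5-exo-tet O-alkylation, loss of 2-methylpropene) and closes γ-lactone ring B. The closest known reaction type is the iodocarbocyclisation–lactonisation of 4-pentenylmalonates, here with an ether oxygen in the chain. C7 is set relative to C6: in the chair-like transition state the 2-bromoallyl arm on C6 is pseudo-equatorial (C6–H eclipsing the alkene), so C11 should add to the face that places the C5 and C8 arms trans on ring A. C8 follows from the E geometry of the alkene, because anti C–C/C–I addition followed by SN2 inversion amounts to syn addition of C11 and O, which gives the trans relationship of the C6 and C9 arms on the lactone (an iodine-assisted SN1 closure on the convex face would give the same product); C11 becomes stereogenic only because the two five-membered rings must be cis-fused. The step needs chemoselectivity among three alkenes and the regiochemistry C11→C7, O→C8: the one-carbon tether allows only the five-membered closure at C7, the 2-bromoallyl alkene is deactivated by bromine and would need a six- or seven-membered closure, and the propenyl group is out of reach.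

Step 8
Reactants: 11 tert-butyl 6-(2-bromoallyl)-4-[(2S,3E)-2-methylpent-3-en-1-yl]-2-oxo-3,7-dioxabicyclo[3.3.0]octane-1-carboxylate
Product: 13 6-(2-bromoallyl)-4-[(2S,3E)-2-methylpent-3-en-1-yl]-3,7-dioxabicyclo[3.3.0]octan-2-one (cis-fused; side chains exo), via carboxylic acid 12 (not isolated)
Conditions: TFA/CH2Cl2 (1:4), 0 → 23 °C; evaporate; PhMe, 110 °C
Reagents that add atoms: none
Why: Acidolysis of the remaining tert-butyl ester and thermal decarboxylation of the α-carboxy lactone, in which protonation of the enol can only give the cis-fused bicycle (C11–H cis to C7–H).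

Step 9
Reactants: 13 6-(2-bromoallyl)-4-[(2S,3E)-2-methylpent-3-en-1-yl]-3,7-dioxabicyclo[3.3.0]octan-2-one
Product: 16 trans-4-[(1R)-3-bromo-1-hydroxybut-3-en-1-yl]-5-[(2S,3E)-2-methylpent-3-en-1-yl]-3-methylenedihydrofuran-2(3H)-one (C6/C7/C8 as in the target), via lithium enolate 14 (not isolated), via lithium alkoxide 15 (not isolated)
Conditions: LiN(SiMe3)2 (1.1 equiv), THF, −78 → 0 °C; AcOH (2 equiv), −78 °C
Reagents that add atoms: none
Why: E1cB β-elimination (retro-oxa-Michael) in which the lactone enolate expels the O6 alkoxide, opening ring A, creating the exocyclic C11=C13 methylene and freeing the C6 hydroxyl in one step; one equivalent of base and a cold acidic quench should limit translactonisation and γ-deprotonation.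

Step 10
Reactants: 17 (R)-3-bromo-2-hydroxy-2-methylpropanoic acid
Product: 19 (S)-2,3-dihydroxy-2-methylpropanoic acid, via sodium glycidate 18 (not isolated)
Conditions: NaOH (3 equiv), H2O, 60 °C; aq. HCl to pH 2; evaporate; EtOAc extraction
Reagents that add atoms: sodium hydroxide, [Na+].[OH-]
Why: Intramolecular displacement of bromide by the tertiary alkoxide gives the glycidate, which hydroxide opens at the CH2 carbon, so the quaternary center is never touched (the descriptor changes from R to S only because the CH2X group changes rank).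

Step 11
Reactants: 19 (S)-2,3-dihydroxy-2-methylpropanoic acid
Product: 21 (S)-2-methyl-2,3-bis(triethylsilyloxy)propanoic acid, via silyl ester 20 (not isolated)
Conditions: Et3SiOTf (3.3 equiv), 2,6-lutidine, CH2Cl2, −78 → 0 °C; then THF/H2O, pH 7 buffer, 23 °C
Reagents that add atoms: triethylsilyl trifluoromethanesulfonate, CC[Si](CC)(CC)OS(=O)(=O)C(F)(F)F
Why: Exhaustive silylation followed by selective hydrolysis of the labile silyl ester should leave both hydroxyls protected as triethylsilyl ethers.

Step 12
Reactants: 16 trans-4-[(1R)-3-bromo-1-hydroxybut-3-en-1-yl]-5-[(2S,3E)-2-methylpent-3-en-1-yl]-3-methylenedihydrofuran-2(3H)-one; 21 (S)-2-methyl-2,3-bis(triethylsilyloxy)propanoic acid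
Product: 23 C6 (S)-2-methyl-2,3-bis(triethylsilyloxy)propanoate ester of 16, via mixed anhydride 22 (not isolated)
Conditions: 21, 2,4,6-trichlorobenzoyl chloride, Et3N, THF, 23 °C; then 16, DMAP, PhMe, 23 → 40 °C
Reagents that add atoms: none
Why: Yamaguchi esterification through the mixed anhydride acylates the only free hydroxyl with retention at C6, and the quaternary α-carbon of the acid cannot epimerise.

Step 13
Reactants: 23 C6 (S)-2-methyl-2,3-bis(triethylsilyloxy)propanoate ester of 16
Product: 24 analogue of 23 in which the C4 bromide is replaced by a 1-hydroxyprop-2-en-1-yl group (C3 carbinol; both C3 epimers)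
Conditions: acrolein (5 equiv), CrCl2 (6 equiv), NiCl2 (2 mol %), DMSO/THF, 23 °C
Reagents that add atoms: acrolein, C=CC=O
Why: Nozaki–Hiyama–Kishi reaction, in which the alkenylchromium formed from the 2-bromoalkene adds 1,2 to acrolein in the presence of the lactone, esters and silyl ethers; the C3 epimers are carried together because C3 becomes sp2 in step 15.

Step 14
Reactants: 24 acyclic bis-allylic alcohol (both C3 epimers)
Product: 25 ten-membered-ring allylic alcohol (C1=C2 Z; C3–OH; exocyclic C4=C15H2; otherwise as the target, side chain as bis(triethylsilyl) ether)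
Conditions: second-generation Grubbs catalyst RuCl2(=CHPh)(PCy3)(H2IMes) (10 mol %), 1,4-benzoquinone (10 mol %), CH2Cl2 (1 mM), 40 °C
Reagents that add atoms: none
Why: Ring-closing metathesis between the vinyl group (C2) and the propenyl group (C1) with loss of propene should close the ten-membered ring with Z geometry (an E olefin in this ring is more strained), the electron-poor C11=C13 and the 1,1-disubstituted C4=C15 alkenes being slow to react.

Step 15
Reactants: 25 ten-membered-ring allylic alcohol
Product: 26 ring dienyl alcohol (C1=C2–C3=C4 with C15H2OH; the target lacking the acetyl group, side chain as bis(triethylsilyl) ether)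
Conditions: Ph3SiOReO3 (5 mol %), Et2O, −50 → 0 °C
Reagents that add atoms: none
Why: Rhenium-oxo-catalysed [3,3] 1,3-transposition of the bis-allylic alcohol through its perrhenate ester, driven by formation of the conjugated trisubstituted diene and a primary alcohol; inside the ring the new C3=C4 bond should form with C2 and C5 cis, as the target requires.

Step 16
Reactants: 26 ring dienyl alcohol
Product: 27 bis(triethylsilyl) ether of the target
Conditions: Ac2O, pyridine, DMAP (cat.), CH2Cl2, 0 °C
Reagents that add atoms: acetic anhydride, CC(=O)OC(C)=O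
Why: Acetylation of the only free hydroxyl, the primary allylic C15–OH.

Step 17
Reactants: 27 bis(triethylsilyl) ether of the target
Product: 28 target (CNP0347302.1)
Conditions: HF·pyridine, pyridine/THF, 0 → 23 °C
Reagents that add atoms: none
Why: Fluoride cleavage of both triethylsilyl ethers under buffered, mildly acidic conditions that should spare the allylic acetate, the hindered ester, the diene and the Michael-acceptor lactone.

**Compound list**

1 | rac-(E)-pent-3-en-2-ol | C/C=C/C(C)O | starting material
2 | (S,E)-pent-3-en-2-ol | C[C@H](O)/C=C/C | intermediate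
3 | (S,E)-4-(vinyloxy)pent-2-ene | C=CO[C@@H](C)/C=C/C | intermediate
4 | (S,E)-3-methylhex-4-enal | O=CC[C@H](C)/C=C/C | intermediate
5 | (2E,5S,6E)-5-methylocta-2,6-dienal | O=C/C=C/C[C@H](C)/C=C/C | intermediate
6 | (4R,5E,8S,9E)-2-bromo-8-methylundeca-1,5,9-trien-4-ol | BrC(=C)C[C@@H](O)/C=C/C[C@H](C)/C=C/C | intermediate
7 | di-tert-butyl malonate | CC(C)(C)OC(=O)CC(=O)OC(C)(C)C | starting material
8 | di-tert-butyl 2-methylenemalonate | C=C(C(=O)OC(C)(C)C)C(=O)OC(C)(C)C | intermediate
9 | di-tert-butyl 2-({[(4R,5E,8S,9E)-2-bromo-8-methylundeca-1,5,9-trien-4-yl]oxy}methyl)malonate | BrC(=C)C[C@@H](OCC(C(=O)OC(C)(C)C)C(=O)OC(C)(C)C)/C=C/C[C@H](C)/C=C/C | intermediate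
10 | di-tert-butyl 5-(2-bromoallyl)-4-[(3S,4E)-1-iodo-3-methylhex-4-en-1-yl]tetrahydrofuran-3,3-dicarboxylate (ring substituents trans; C8–I anti to the C7–C11 bond) | BrC(=C)C[C@H]1OCC(C(=O)OC(C)(C)C)(C(=O)OC(C)(C)C)[C@@H]1[C@H](I)C[C@H](C)/C=C/C | intermediate
11 | tert-butyl 6-(2-bromoallyl)-4-[(2S,3E)-2-methylpent-3-en-1-yl]-2-oxo-3,7-dioxabicyclo[3.3.0]octane-1-carboxylate (cis-fused; side chains exo) | BrC(=C)C[C@H]1OC[C@]2(C(=O)OC(C)(C)C)C(=O)O[C@@H](C[C@H](C)/C=C/C)[C@H]12 | intermediate
12 | 6-(2-bromoallyl)-4-[(2S,3E)-2-methylpent-3-en-1-yl]-2-oxo-3,7-dioxabicyclo[3.3.0]octane-1-carboxylic acid | BrC(=C)C[C@H]1OC[C@]2(C(O)=O)C(=O)O[C@@H](C[C@H](C)/C=C/C)[C@H]12 | intermediate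
13 | 6-(2-bromoallyl)-4-[(2S,3E)-2-methylpent-3-en-1-yl]-3,7-dioxabicyclo[3.3.0]octan-2-one (cis-fused; side chains exo) | BrC(=C)C[C@H]1OC[C@@H]2C(=O)O[C@@H](C[C@H](C)/C=C/C)[C@H]12 | intermediate
14 | lithium enolate of 13 | BrC(=C)C[C@H]1OCC2=C([O-])O[C@@H](C[C@H](C)/C=C/C)[C@H]12.[Li+] | intermediate
15 | lithium alkoxide of 16 | BrC(=C)C[C@@H]([O-])[C@@H]1C(=C)C(=O)O[C@H]1C[C@H](C)/C=C/C.[Li+] | intermediate
16 | trans-4-[(1R)-3-bromo-1-hydroxybut-3-en-1-yl]-5-[(2S,3E)-2-methylpent-3-en-1-yl]-3-methylenedihydrofuran-2(3H)-one | BrC(=C)C[C@@H](O)[C@@H]1C(=C)C(=O)O[C@H]1C[C@H](C)/C=C/C | intermediate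
17 | (R)-3-bromo-2-hydroxy-2-methylpropanoic acid | OC(=O)[C@@](C)(O)CBr | starting material
18 | sodium (S)-2-methyloxirane-2-carboxylate | [O-]C(=O)[C@@]1(C)OC1.[Na+] | intermediate
19 | (S)-2,3-dihydroxy-2-methylpropanoic acid | OC(=O)[C@@](C)(O)CO | intermediate
20 | triethylsilyl (S)-2-methyl-2,3-bis(triethylsilyloxy)propanoate | CC[Si](CC)(CC)OC(=O)[C@@](C)(O[Si](CC)(CC)CC)CO[Si](CC)(CC)CC | intermediate
21 | (S)-2-methyl-2,3-bis(triethylsilyloxy)propanoic acid | OC(=O)[C@@](C)(O[Si](CC)(CC)CC)CO[Si](CC)(CC)CC | intermediate
22 | mixed anhydride of 21 and 2,4,6-trichlorobenzoic acid | O=C(OC(=O)[C@@](C)(O[Si](CC)(CC)CC)CO[Si](CC)(CC)CC)c1c(Cl)cc(Cl)cc1Cl | intermediate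
23 | C6 (S)-2-methyl-2,3-bis(triethylsilyloxy)propanoate ester of 16 | BrC(=C)C[C@@H](OC(=O)[C@@](C)(O[Si](CC)(CC)CC)CO[Si](CC)(CC)CC)[C@@H]1C(=C)C(=O)O[C@H]1C[C@H](C)/C=C/C | intermediate
24 | analogue of 23 with 1-hydroxyprop-2-en-1-yl at C4 in place of bromine (C3 epimers) | C=CC(O)C(=C)C[C@@H](OC(=O)[C@@](C)(O[Si](CC)(CC)CC)CO[Si](CC)(CC)CC)[C@@H]1C(=C)C(=O)O[C@H]1C[C@H](C)/C=C/C | intermediate
25 | ten-membered-ring allylic alcohol (C1=C2 Z; C3–OH; C4=C15H2; stereocenters C6, C7, C8, C10 as in the target; C3 epimers) | C=C1C(=O)O[C@H]2C[C@H](C)/C=C\C(O)C(=C)C[C@@H](OC(=O)[C@@](C)(O[Si](CC)(CC)CC)CO[Si](CC)(CC)CC)[C@H]12 | intermediate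
26 | ring dienyl alcohol (C15–OH; otherwise as 27) | C=C1C(=O)O[C@H]2C[C@H](C)/C=C\C=C(\CO)C[C@@H](OC(=O)[C@@](C)(O[Si](CC)(CC)CC)CO[Si](CC)(CC)CC)[C@H]12 | intermediate
27 | bis(triethylsilyl) ether of the target | C=C1C(=O)O[C@H]2C[C@H](C)/C=C\C=C(\COC(C)=O)C[C@@H](OC(=O)[C@@](C)(O[Si](CC)(CC)CC)CO[Si](CC)(CC)CC)[C@H]12 | intermediate
28 | CNP0347302.1 | C=C1C(=O)O[C@H]2C[C@H](C)/C=C\C=C(\COC(C)=O)C[C@@H](OC(=O)[C@@](C)(O)CO)[C@H]12 | target

**Totals**

Total step count: 17. Longest linear sequence: 14 steps (steps 1–4, 6–9 and 12–17).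

**Steps most likely to fail**

Step 7. The C–C closure may show poor facial selectivity (the C5 and C8 arms ending cis on ring A), or the activated malonate may lose the tether by retro-oxa-Michael fragmentation before it cyclises. The fallback sets out from 9 and comes back at 11. It is an oxidative free-radical cyclisation with Mn(OAc)3·2H2O (2.2 equiv) and Cu(OAc)2 (1 equiv) in AcOH at 60 °C. The neutral malonyl radical cannot expel the alkoxide, and it should close 5-exo through a chair-like transition state with the C6 arm pseudo-equatorial. The C8 radical is then oxidised by Cu(OAc)2 and captured on the convex face by the cis tert-butyl ester. This fallback makes no compound outside the list (F0).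

Step 14. Oligomerisation may outrun ring closure, the new olefin may form with E geometry, or a ruthenium hydride may isomerise the bis-allylic alcohol. The fallback sets out from 23 and comes back at 25, closing the ring at C3–C4 instead of C1=C2. The electron-rich propenyl group of 23 is cleaved selectively (OsO4 cat., N-methylmorpholine N-oxide; then NaIO4) to the C1 aldehyde F1. A Z-selective Wittig reaction with the ylide from (1,3-dioxolan-2-ylmethyl)triphenylphosphonium bromide (NaN(SiMe3)2, THF, −78 °C) gives the (Z)-alkenyl dioxolane F2. Mild hydrolysis (aqueous oxalic acid on silica) gives the (Z)-enal F3. An intramolecular Nozaki–Hiyama–Kishi reaction (CrCl2, NiCl2 cat., DMSO/THF, high dilution) between the C4 alkenyl bromide and the C3 aldehyde then gives 25.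

Step 15. The bis-allylic perrhenate may ionise to a pentadienyl cation and eliminate, or the hydroxyl may migrate toward C1 instead of C15. The fallback sets out from 25 and comes back at 27, bypassing 26. SOCl2 in Et2O at 0 °C should convert the alcohol with allylic shift into the primary, conjugated allylic chloride F4. Displacement with CsOAc and 18-crown-6 in PhMe (SN2 at the primary allylic carbon) then gives 27.

**Further compounds**

F0 | step 7 | none | none
F1 | step 14 | C1 aldehyde from cleavage of the propenyl group of 23 | BrC(=C)C[C@@H](OC(=O)[C@@](C)(O[Si](CC)(CC)CC)CO[Si](CC)(CC)CC)[C@@H]1C(=C)C(=O)O[C@H]1C[C@H](C)C=O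
F2 | step 14 | (Z)-alkenyl dioxolane | BrC(=C)C[C@@H](OC(=O)[C@@](C)(O[Si](CC)(CC)CC)CO[Si](CC)(CC)CC)[C@@H]1C(=C)C(=O)O[C@H]1C[C@H](C)/C=C\C1OCCO1
F3 | step 14 | (Z)-enal | BrC(=C)C[C@@H](OC(=O)[C@@](C)(O[Si](CC)(CC)CC)CO[Si](CC)(CC)CC)[C@@H]1C(=C)C(=O)O[C@H]1C[C@H](C)/C=C\C=O
F4 | step 15 | C15 allylic chloride with the ring diene in place | C=C1C(=O)O[C@H]2C[C@H](C)/C=C\C=C(\CCl)C[C@@H](OC(=O)[C@@](C)(O[Si](CC)(CC)CC)CO[Si](CC)(CC)CC)[C@H]12
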